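The chroman half is cut back to three alkynes, so that benzene ring C and dihydropyran ring D are made together, with three new C–C bonds, by one ruthenium-catalysed [2+2+2] cyclotrimerisation. The step exploits the fact that C8a and C8 of ring C can come from an ynol ether whose oxygen is already O1, C4a and C5 from a benzofuran-capped alkyne held to it through O1, C2, C3 and C4, and C6 and C7 from ethynylboronate, whose boron marks the C7 hydroxyl. The precursor is therefore a 1,7-diyne: the complete, MOM-protected benzofuran (rings A and B) bearing on its furan carbon a hexynyl chain that ends in a tertiary ethynyl ether.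

Key step: step 8

Remark on numbering: O1, C2, C3, C4, C4a, C5–C8 and C8a are chroman atoms; ring A is the benzo ring and ring B the furan of the benzofuran, ring C the chroman benzene ring, ring D the dihydropyran.

Remark on ring A: 2,4,6-trihydroxybenzaldehyde and 3-methylbut-2-en-1-ol are taken as the commercial entry. The 1,1-dimethylallyl group is introduced by Claisen rearrangement from the oxygen para to the formyl group of a symmetric ether. Rearrangement from the ortho oxygen of such phloroglucinol carbonyl compounds tends to run on to the open para carbon and would give the normal prenyl isomer. Ynol ether 14 is thermally labile (retro-ene loss of ketene) and is kept at or below 0 °C and used at once.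

Step 1
Reactants: 1 2,4,6-trihydroxybenzaldehyde; 2 3-methylbut-2-en-1-ol
Product: 3 2,6-dihydroxy-4-(3-methylbut-2-enyloxy)benzaldehyde
Conditions: PPh3, DIAD, THF, 0 °C → rt
Reagents that add atoms: none
Why: Mitsunobu etherification should select the C4 hydroxyl, the most acidic one and the one not engaged with the formyl group, and avoids the C-alkylation that an allyl halide and base can cause on a phloroglucinol.

Step 2
Reactants: 3 2,6-dihydroxy-4-(3-methylbut-2-enyloxy)benzaldehyde
Product: 4 2,4,6-trihydroxy-3-(2-methylbut-3-en-2-yl)benzaldehyde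
Conditions: PhNEt2, 190 °C, argon, sealed tube, short reaction time
Reagents that add atoms: none
Why: Aromatic Claisen rearrangement ([3,3] shift with allyl inversion) places the 1,1-dimethylallyl group on an ortho carbon; the two ortho carbons of 3 are equivalent by symmetry and the para carbon is blocked by the formyl group, so neither a regioisomer nor a para (Claisen–Cope) product can persist.

Step 3
Reactants: 4 2,4,6-trihydroxy-3-(2-methylbut-3-en-2-yl)benzaldehyde
Product: 5 2-hydroxy-4,6-bis(methoxymethoxy)-3-(2-methylbut-3-en-2-yl)benzaldehyde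
Conditions: MOMCl (2.2 equiv), iPr2NEt, CH2Cl2, 0 °C → rt
Reagents that add atoms: chloromethyl methyl ether, COCCl
Why: O-alkylation (acetal formation) should take the non-chelated C4 hydroxyl first and then the C6 hydroxyl, leaving the C2 hydroxyl, which is shielded by the tertiary allyl group and pressed into the hydrogen bond to the formyl oxygen, free for the later furan closure.

Step 4
Reactants: 5 2-hydroxy-4,6-bis(methoxymethoxy)-3-(2-methylbut-3-en-2-yl)benzaldehyde
Product: 6 2-(2,2-dibromoethenyl)-3,5-bis(methoxymethoxy)-6-(2-methylbut-3-en-2-yl)phenol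
Conditions: CBr4, PPh3, Et3N, CH2Cl2, 0 °C
Reagents that add atoms: tetrabromomethane, BrC(Br)(Br)Br
Why: Ramirez dibromo-olefination (first stage of the Corey–Fuchs sequence) converts salicylaldehydes directly into 2-(2,2-dibromovinyl)phenols, and the amine buffer keeps HBr away from the MOM acetals.

Step 5
Reactants: 7 ethyl pent-4-ynoate
Product: 8 2-methylhex-5-yn-2-ol
Conditions: MeMgBr (3.3 equiv), THF, 0 °C → rt; aq. NH4Cl
Reagents that add atoms: methylmagnesium bromide, C[Mg]Br
Why: Double Grignard addition to the ester gives the tertiary alcohol, a third equivalent being consumed by the terminal alkyne, which is restored on work-up.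

Step 6
Reactants: 6 2-(2,2-dibromoethenyl)-3,5-bis(methoxymethoxy)-6-(2-methylbut-3-en-2-yl)phenol; 8 2-methylhex-5-yn-2-ol
Product: 10 6-[4,6-bis(methoxymethoxy)-7-(2-methylbut-3-en-2-yl)-1-benzofuran-2-yl]-2-methylhex-5-yn-2-ol, via 2-bromobenzofuran 9 (not isolated)
Conditions: CuI (5 mol %), K3PO4, THF, 80 °C; then 8, Pd(PPh3)2Cl2 (3 mol %), iPr2NH, 60 °C, same flask
Reagents that add atoms: none
Why: Copper-catalysed intramolecular Ullmann-type C–O coupling of the phenol with the cis bromide of the dibromo-olefin closes ring B to the 2-bromobenzofuran, which then undergoes Sonogashira coupling with 8 without isolation of the electron-rich bromide.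

Step 7
Reactants: 10 6-[4,6-bis(methoxymethoxy)-7-(2-methylbut-3-en-2-yl)-1-benzofuran-2-yl]-2-methylhex-5-yn-2-ol; 11 trichloroethene
Product: 14 2-[5-(ethynyloxy)-5-methylhex-1-yn-1-yl]-4,6-bis(methoxymethoxy)-7-(2-methylbut-3-en-2-yl)-1-benzofuran, via dichlorovinyl ether 12 (not isolated), via lithium acetylide 13 (not isolated)
Conditions: KH (1.2 equiv), THF, 0 °C → rt; 11, −50 °C → rt; n-BuLi (2.5 equiv), −78 → −40 °C; MeOH, −78 °C; filtration through basic alumina at 0 °C
Reagents that add atoms: none
Why: In this trichloroethene route to ynol ethers the potassium alkoxide adds to dichloroacetylene generated in situ to give the (E)-1,2-dichlorovinyl ether, which n-BuLi converts by elimination and chlorine–lithium exchange into the lithium alkynyl ether that methanol protonates cold; at −78 °C the arene, the acetals and the internal alkyne should not be touched.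

Step 8
Reactants: 14 2-[5-(ethynyloxy)-5-methylhex-1-yn-1-yl]-4,6-bis(methoxymethoxy)-7-(2-methylbut-3-en-2-yl)-1-benzofuran; 15 2-ethynyl-4,4,5,5-tetramethyl-1,3,2-dioxaborolane
Product: 16 2-{5-[4,6-bis(methoxymethoxy)-7-(2-methylbut-3-en-2-yl)-1-benzofuran-2-yl]-2,2-dimethylchroman-7-yl}-4,4,5,5-tetramethyl-1,3,2-dioxaborolane
Conditions: Cp*RuCl(cod) (10 mol %), 15 (4 equiv), ClCH2CH2Cl, rt, argon; 14 added over 4 h by syringe pump
Reagents that add atoms: none
Why: Proposed new method: the Cp*RuCl fragment should couple the two tethered alkynes of 14 oxidatively to a ruthenacyclopentadiene (C4a–C8a bond), into which the alkynylboronate inserts before reductive elimination releases the arene (C5–C6 and C7–C8 bonds). The closest known reaction type is the ruthenium- or rhodium-catalysed [2+2+2] cycloaddition of tethered 1,6- and 1,7-diynes with ethynylboronates and other monoalkynes, including aryl ynol-ether diynes; a tertiary-alkyl ynol-ether diyne has not been used in it. Ring D closes in the oxidative-coupling event across the four-atom tether O1–C2–C3–C4, helped by the gem-dimethyl group at C2, and ring C closes by the insertion and reductive elimination that complete the annulation; no stereocentre is formed. The selectivity needed is insertion of 15 with boron at C7, meta to the benzofuran-bearing C5, which the single substituted diyne terminus should secure because the boryl-bearing carbon joins the unhindered C8 end of the metallacycle. Self-trimerisation of the diyne is held back by its slow addition to excess 15, and the neutral room-temperature medium should spare the ynol ether, the 1,1-dimethylallyl group, the acetals and the benzofuran.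

Step 9
Reactants: 16 2-{5-[4,6-bis(methoxymethoxy)-7-(2-methylbut-3-en-2-yl)-1-benzofuran-2-yl]-2,2-dimethylchroman-7-yl}-4,4,5,5-tetramethyl-1,3,2-dioxaborolane
Product: 17 5-[4,6-bis(methoxymethoxy)-7-(2-methylbut-3-en-2-yl)-1-benzofuran-2-yl]-2,2-dimethylchroman-7-ol
Conditions: NaBO3·4H2O, THF/H2O, rt
Reagents that add atoms: sodium perborate, [Na+].[O-]OB=O
Why: Oxidative ipso-hydroxylation of the arylboronate (peroxide attack at boron, 1,2-aryl shift to oxygen, hydrolysis) gives the C7 phenol under conditions that should not epoxidise the vinyl group or cleave the acetals.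

Step 10
Reactants: 17 5-[4,6-bis(methoxymethoxy)-7-(2-methylbut-3-en-2-yl)-1-benzofuran-2-yl]-2,2-dimethylchroman-7-ol
Product: 18 2-(7-hydroxy-2,2-dimethylchroman-5-yl)-7-(2-methylbut-3-en-2-yl)-1-benzofuran-4,6-diol (CNP0300714.0)
Conditions: HCl (1.25 M in MeOH), rt, argon
Reagents that add atoms: none
Why: Acid-catalysed acetal solvolysis removes both MOM groups, and dilute methanolic HCl should leave the 1,1-dimethylallyl group alone because Markovnikov protonation of its monosubstituted alkene, the entry to cyclisation onto the C6 phenol, is slow.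

Compound list
1 | 2,4,6-trihydroxybenzaldehyde | O=Cc1c(O)cc(O)cc1O | starting material
2 | 3-methylbut-2-en-1-ol | CC(C)=CCO | starting material
3 | 2,6-dihydroxy-4-(3-methylbut-2-enyloxy)benzaldehyde | CC(C)=CCOc1cc(O)c(C=O)c(O)c1 | intermediate
4 | 2,4,6-trihydroxy-3-(2-methylbut-3-en-2-yl)benzaldehyde | C=CC(C)(C)c1c(O)cc(O)c(C=O)c1O | intermediate
5 | 2-hydroxy-4,6-bis(methoxymethoxy)-3-(2-methylbut-3-en-2-yl)benzaldehyde | C=CC(C)(C)c1c(OCOC)cc(OCOC)c(C=O)c1O | intermediate
6 | 2-(2,2-dibromoethenyl)-3,5-bis(methoxymethoxy)-6-(2-methylbut-3-en-2-yl)phenol | C=CC(C)(C)c1c(OCOC)cc(OCOC)c(C=C(Br)Br)c1O | intermediate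
7 | ethyl pent-4-ynoate | C#CCCC(=O)OCC | starting material
8 | 2-methylhex-5-yn-2-ol | C#CCCC(C)(C)O | intermediate
9 | 2-bromo-4,6-bis(methoxymethoxy)-7-(2-methylbut-3-en-2-yl)-1-benzofuran | C=CC(C)(C)c1c(OCOC)cc(OCOC)c2cc(Br)oc12 | intermediate
10 | 6-[4,6-bis(methoxymethoxy)-7-(2-methylbut-3-en-2-yl)-1-benzofuran-2-yl]-2-methylhex-5-yn-2-ol | C=CC(C)(C)c1c(OCOC)cc(OCOC)c2cc(C#CCCC(C)(C)O)oc12 | intermediate
11 | trichloroethene | ClC=C(Cl)Cl | starting material
12 | 2-{5-[(E)-1,2-dichloroethenyloxy]-5-methylhex-1-yn-1-yl}-4,6-bis(methoxymethoxy)-7-(2-methylbut-3-en-2-yl)-1-benzofuran | C=CC(C)(C)c1c(OCOC)cc(OCOC)c2cc(C#CCCC(C)(C)O/C(Cl)=C\Cl)oc12 | intermediate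
13 | lithium acetylide of 14 (lithium on the terminal ynol ether carbon) | C=CC(C)(C)c1c(OCOC)cc(OCOC)c2cc(C#CCCC(C)(C)OC#C[Li])oc12 | intermediate
14 | 2-[5-(ethynyloxy)-5-methylhex-1-yn-1-yl]-4,6-bis(methoxymethoxy)-7-(2-methylbut-3-en-2-yl)-1-benzofuran | C=CC(C)(C)c1c(OCOC)cc(OCOC)c2cc(C#CCCC(C)(C)OC#C)oc12 | intermediate
15 | 2-ethynyl-4,4,5,5-tetramethyl-1,3,2-dioxaborolane | C#CB1OC(C)(C)C(C)(C)O1 | starting material
16 | 2-{5-[4,6-bis(methoxymethoxy)-7-(2-methylbut-3-en-2-yl)-1-benzofuran-2-yl]-2,2-dimethylchroman-7-yl}-4,4,5,5-tetramethyl-1,3,2-dioxaborolane | C=CC(C)(C)c1c(OCOC)cc(OCOC)c2cc(-c3cc(B5OC(C)(C)C(C)(C)O5)cc4c3CCC(C)(C)O4)oc12 | intermediate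
17 | 5-[4,6-bis(methoxymethoxy)-7-(2-methylbut-3-en-2-yl)-1-benzofuran-2-yl]-2,2-dimethylchroman-7-ol | C=CC(C)(C)c1c(OCOC)cc(OCOC)c2cc(-c3cc(O)cc4c3CCC(C)(C)O4)oc12 | intermediate
18 | 2-(7-hydroxy-2,2-dimethylchroman-5-yl)-7-(2-methylbut-3-en-2-yl)-1-benzofuran-4,6-diol | C=CC(C)(C)c1c(O)cc(O)c2cc(-c3cc(O)cc4c3CCC(C)(C)O4)oc12 | target

Total step count: 10
Longest linear sequence: 9 steps (steps 1–4 and 6–10, from 1 to 18); step 5 is a one-step side branch.

Steps most likely to fail

Step 8. The ynol ether may be lost to hydration, oligomerisation or retro-ene fragmentation before the metallacycle forms. The 1,7-diyne may also cyclise too slowly, so that the alkynylboronate trimerises, or insertion may place boron at C6. The fallback uses known chemistry only: ring C and ring D are brought in as a preformed chroman and joined to the benzofuran by Suzuki–Miyaura coupling. It sets out from 6 and returns at 17.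
- Phloroglucinol (in excess) is condensed with isoprene (Amberlyst 15, THF/heptane, 70 °C) to 2,2-dimethylchroman-5,7-diol F1.
- The unhindered C7 hydroxyl is silylated (TIPSCl, imidazole, DMF, 0 °C) to 2,2-dimethyl-7-(triisopropylsilyloxy)chroman-5-ol F2.
- Triflation (Tf2O, pyridine, CH2Cl2, 0 °C) should give 2,2-dimethyl-7-(triisopropylsilyloxy)chroman-5-yl trifluoromethanesulfonate F3.
- Miyaura borylation (B2pin2, Pd(dppf)Cl2, KOAc, dioxane, 80 °C) should give 2-[2,2-dimethyl-7-(triisopropylsilyloxy)chroman-5-yl]-4,4,5,5-tetramethyl-1,3,2-dioxaborolane F4.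
- Dibromo-olefin 6 is cyclised as in step 6 (CuI, K3PO4, THF, 80 °C) to bromide 9. F4, Pd(PPh3)4 and aqueous K3PO4 are then added to the same flask to give {5-[4,6-bis(methoxymethoxy)-7-(2-methylbut-3-en-2-yl)-1-benzofuran-2-yl]-2,2-dimethylchroman-7-yloxy}triisopropylsilane F5.
- Bu4NF in THF frees the C7 phenol, which is 17.

Step 7. The hindered tertiary alkoxide may add too slowly to dichloroacetylene, butyllithium may metallate the arene or the propargylic position, or the product may lose ketene or hydrate during isolation. The fallback builds the ynol ether from a formate instead, a known route. It sets out from 10 and returns at 14.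
- Formylation (acetic formic anhydride, pyridine, DMAP, 0 °C → rt) should give 6-[4,6-bis(methoxymethoxy)-7-(2-methylbut-3-en-2-yl)-1-benzofuran-2-yl]-2-methylhex-5-yn-2-yl formate F6.
- Wittig-type dichloromethylenation of the formate (PPh3, CCl4, THF, 60 °C) should give 2-[5-(2,2-dichloroethenyloxy)-5-methylhex-1-yn-1-yl]-4,6-bis(methoxymethoxy)-7-(2-methylbut-3-en-2-yl)-1-benzofuran F7.
- n-BuLi (THF, −78 → −40 °C) followed by cold methanol converts F7 through acetylide 13 into 14, whose cold solution is taken straight into step 8.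

Step 3. The second MOM group may go onto O2 in place of O6, or all three hydroxyls may be alkylated. The fallback differentiates the two oxygens beside the formyl group before the rearrangement, while they are still equivalent. It sets out from 3 and returns at 5.
- One equivalent of MOMCl with iPr2NEt (CH2Cl2, 0 °C) should give 2-hydroxy-6-(methoxymethoxy)-4-(3-methylbut-2-enyloxy)benzaldehyde F8, the remaining hydroxyl staying chelated.
- Claisen rearrangement (PhNEt2, 190 °C) should then give 2,4-dihydroxy-6-(methoxymethoxy)-3-(2-methylbut-3-en-2-yl)benzaldehyde F9. Migration to C3 is expected from the bond fixation imposed by the chelated o-hydroxy aldehyde, as for 4-allyloxy-2-hydroxyaryl carbonyl compounds, and from the smaller neighbour (OH against OMOM).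
- MOMCl and iPr2NEt on the non-chelated C4 hydroxyl give 5.

Further compounds
F1 | step 8 | 2,2-dimethylchroman-5,7-diol | CC1(C)CCc2c(O)cc(O)cc2O1
F2 | step 8 | 2,2-dimethyl-7-(triisopropylsilyloxy)chroman-5-ol | CC1(C)CCc2c(O)cc(O[Si](C(C)C)(C(C)C)C(C)C)cc2O1
F3 | step 8 | 2,2-dimethyl-7-(triisopropylsilyloxy)chroman-5-yl trifluoromethanesulfonate | CC1(C)CCc2c(OS(=O)(=O)C(F)(F)F)cc(O[Si](C(C)C)(C(C)C)C(C)C)cc2O1
F4 | step 8 | 2-[2,2-dimethyl-7-(triisopropylsilyloxy)chroman-5-yl]-4,4,5,5-tetramethyl-1,3,2-dioxaborolane | CC1(C)CCc2c(B3OC(C)(C)C(C)(C)O3)cc(O[Si](C(C)C)(C(C)C)C(C)C)cc2O1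
F5 | step 8 | {5-[4,6-bis(methoxymethoxy)-7-(2-methylbut-3-en-2-yl)-1-benzofuran-2-yl]-2,2-dimethylchroman-7-yloxy}triisopropylsilane | C=CC(C)(C)c1c(OCOC)cc(OCOC)c2cc(-c3cc(O[Si](C(C)C)(C(C)C)C(C)C)cc4c3CCC(C)(C)O4)oc12
F6 | step 7 | 6-[4,6-bis(methoxymethoxy)-7-(2-methylbut-3-en-2-yl)-1-benzofuran-2-yl]-2-methylhex-5-yn-2-yl formate | C=CC(C)(C)c1c(OCOC)cc(OCOC)c2cc(C#CCCC(C)(C)OC=O)oc12
F7 | step 7 | 2-[5-(2,2-dichloroethenyloxy)-5-methylhex-1-yn-1-yl]-4,6-bis(methoxymethoxy)-7-(2-methylbut-3-en-2-yl)-1-benzofuran | C=CC(C)(C)c1c(OCOC)cc(OCOC)c2cc(C#CCCC(C)(C)OC=C(Cl)Cl)oc12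
F8 | step 3 | 2-hydroxy-6-(methoxymethoxy)-4-(3-methylbut-2-enyloxy)benzaldehyde | CC(C)=CCOc1cc(O)c(C=O)c(OCOC)c1
F9 | step 3 | 2,4-dihydroxy-6-(methoxymethoxy)-3-(2-methylbut-3-en-2-yl)benzaldehyde | C=CC(C)(C)c1c(O)cc(OCOC)c(C=O)c1O
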